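The leftover came first. In Friday's run, at 8.00 min, intermediate, target and starting material summed to 84.7 % of the charge, and in Saturday's run, with 4 equiv of second reagent against Friday's 1 equiv, to 84.3 %. I took the missing part as quenched substrate and 84.7 % as the ceiling for the new flask, which has Friday's impurity and Thursday's second reagent.

all flasks: starting material 12 mM

| flask | partner | second reagent | protic impurity | remark | time |
|---|---|---|---|---|---|
| Friday's | 3 equiv | 1 equiv | 2.4 mM | run made earlier |  |
| Saturday's | 3 equiv | 4 equiv | 2.4 mM | run made earlier |  |
| Thursday's | 3 equiv | 2 equiv | 1.2 mM | run made earlier |  |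
| flask | 3.00 equiv | 2.00 equiv | 2.40 mM |  | 6.0 min |

| run | time / min | intermediate / % | target / % | starting material / % |
|---|---|---|---|---|
| Friday's | 0.333 | 38.5 | 1.0 | 52.1 |
| Friday's | 0.667 | 53.0 | 4.2 | 29.1 |
| Friday's | 1.33 | 63.4 | 10.9 | 9.7 |
| Friday's | 3.00 | 57.3 | 25.4 | 1.1 |
| Friday's | 8.00 | 36.0 | 48.7 | 0 |
| Saturday's | 0.333 | 34.1 | 4.7 | 51.9 |
| Saturday's | 0.667 | 43.5 | 14.8 | 29.2 |
| Saturday's | 1.33 | 42.1 | 33.3 | 11.2 |
| Saturday's | 3.00 | 23.9 | 60.2 | 0.6 |
| Saturday's | 8.00 | 4.2 | 80.1 | 0 |
| Thursday's | 0.333 | 37.1 | 2.4 | 55.2 |
| Thursday's | 0.667 | 51.8 | 8.8 | 32.4 |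
| Thursday's | 1.33 | 58.5 | 21.9 | 13.0 |
| Thursday's | 3.00 | 45.2 | 45.9 | 1.0 |
| Thursday's | 8.00 | 19.9 | 73.6 | 0.1 |

(standard deviation of a reading: 0.5 percentage points)

- time, not beyond 6.0 min, at which the flask holds most intermediate
- the amount of intermediate, in percent of the starting material charged, at that time

How fast did starting material go? Friday's starting material gave a half-life of 0.418 min between 0.667 min and 1.33 min.

How fast did intermediate leave at 2.00 equiv? Thursday's target gain over that interval, divided by the mean intermediate, gave a pseudo-first-order half-life of 1.93 min.

The first half-life over the second, 0.216, I called the drain ratio. For two first-order steps in a row, it is also starting material over intermediate at the peak.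

When and how high was the peak? Counting with those half-lives, I reckoned 1.18 min, earlier than the limit of 6.0 min, and the ceiling times the ratio raised to r/(1-r), with r the drain ratio, gave 55.5 %.

The forecast, by its own route, said 1.2 min and 54.5 %: “The flask is Thursday's run with Friday's impurity”.

The flask gave 55.1 % at 1.17 min.

    starting material + partner → intermediate (k = 0.810 /M/s)
    second reagent + intermediate → target (k = 0.280 /M/s)
    starting material + protic impurity → quenched substrate (k = 3.30 /M/s)
    2 second reagent → homo dimer (k = 0.0340 /M/s)

With concentrations as charged, the half-life of starting material by the partner path, 0.40 min, was shorter than that of intermediate by the path to target, 1.7 min. At its peak the flask held starting material and intermediate in the ratio 0.248, beside the drain ratio of 0.216. For the neighbouring flask with 12.0 equiv of partner, I divided the drain ratio by the rise in partner, to 0.0541, and took 94.3 % as its ceiling, so the same rule gave 79.8 %; that flask reached 79.6 %.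

The numbers in the tables are simulated on assumed constants; noise was put on by code.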